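The cyclohexane ring of the quinic acid core is disconnected at C3–C4, the bond flanked by the cis-disposed O3 and O4 that lie trans to O5. A SmI2 pinacol cyclization of an acyclic 1,6-dialdehyde forges this bond, closes the six-membered ring and sets C3 and C4 in one operation under control of the C5 silyloxy stereocentre. The dialdehyde holds C1 as a pivalaldehyde-derived dioxolanone made from (S)-malic acid, a CH2CHO arm (C2–C3) and a CH2CH(OTBS)CHO arm (C6–C5–C4) whose carbinol is set by a reagent-controlled reduction. Selective silylation, succinylation, caffeoylation and one acid treatment complete the triester.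

Key step: step 7

Remark: ring positions are numbered as in quinic acid (C1 quaternary; O1, O3 and O4 on one face, O5 and the carboxyl carbon on the other), and stannane 6 is assumed to be a catalogue reagent.

Step 1
Reactants: 1 (S)-malic acid; 2 pivalaldehyde
Product: 3 [(2S,4S)-2-tert-butyl-5-oxo-1,3-dioxolan-4-yl]acetic acid (tert-butyl cis to the CH2CO2H arm)
Conditions: TsOH·H2O (cat.), H2SO4 (cat.), pentane, reflux, Dean–Stark trap; recrystallisation
Reagents that add atoms: none
Why: Acid-catalysed acetalization of the α-hydroxy acid unit with azeotropic removal of water closes the five-membered dioxolanone in preference to the six-membered alternative and, under thermodynamic control, places the tert-butyl group cis to the CH2CO2H arm, while the malic acid stereocentre is not touched.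

Step 2
Reactants: 3 [(2S,4S)-2-tert-butyl-5-oxo-1,3-dioxolan-4-yl]acetic acid; 4 allyl bromide
Product: 5 [(2S,4S)-2-tert-butyl-5-oxo-4-(prop-2-en-1-yl)-1,3-dioxolan-4-yl]acetic acid (CH2CO2H cis and allyl trans to tert-butyl)
Conditions: LiN(SiMe3)2 (2.2 equiv), THF, −78 °C; then 4, −78 → −20 °C; aqueous HCl work-up
Reagents that add atoms: none
Why: Diastereoselective enolate alkylation (self-regeneration of stereocentres): the carboxylate–enolate dianion is planar at the former stereocentre and allyl bromide attacks the face opposite the tert-butyl group, so allyl takes the place of the original hydrogen and the future C1 is set.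

Step 3
Reactants: 5 allylated dioxolanone acid; 6 (E)-tributyl(2-phenylethenyl)stannane
Product: 8 (2S,5S)-2-tert-butyl-5-[(3E)-2-oxo-4-phenylbut-3-en-1-yl]-5-(prop-2-en-1-yl)-1,3-dioxolan-4-one, via acid chloride 7 (not isolated)
Conditions: (COCl)2, DMF (cat.), CH2Cl2, 0 °C → rt, evaporate; then 6, PdCl2(PPh3)2 (3 mol %), toluene, 70 °C
Reagents that add atoms: none
Why: Stille acyl coupling: the acid chloride adds oxidatively to zerovalent palladium, the styryl group is transferred from tin with retention of the E geometry and reductive elimination gives the enone under neutral conditions that leave the hindered acetal-lactone, the allyl group and the quaternary centre untouched.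

Step 4
Reactants: 8 styryl ketone
Product: 9 (2S,5S)-2-tert-butyl-5-[(2R,3E)-2-hydroxy-4-phenylbut-3-en-1-yl]-5-(prop-2-en-1-yl)-1,3-dioxolan-4-one
Conditions: (S)-2-methyl-CBS-oxazaborolidine (20 mol %), catecholborane (1.8 equiv), toluene, −78 °C; MeOH quench
Reagents that add atoms: none
Why: Corey–Bakshi–Shibata reduction: the ketone binds to the boron of the (S)-oxazaborolidine anti to the styryl group, which plays the part of the large substituent as aryl does in aryl alkyl ketones, and hydride from the coordinated catecholborane should reach the carbonyl face that gives the (R)-carbinol (the future C5) under reagent control, while catecholborane at −78 °C neither hydroborates the allyl group nor reduces the lactone.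

Step 5
Reactants: 9 (R)-allylic alcohol
Product: 10 (2S,5S)-2-tert-butyl-5-[(2R,3E)-2-(tert-butyldimethylsilyloxy)-4-phenylbut-3-en-1-yl]-5-(prop-2-en-1-yl)-1,3-dioxolan-4-one
Conditions: TBSCl, imidazole, DMF, 0 °C → rt
Reagents that add atoms: tert-butyldimethylsilyl chloride, CC(C)(C)[Si](C)(C)Cl
Why: Silylation of a secondary allylic alcohol by TBSCl through the N-silylimidazolium ion is a standard protection that touches no stereocentre and no other functional group.

Step 6
Reactants: 10 silyl ether diene
Product: 11 (2S,5R)-2-tert-butyl-5-(2-oxoethyl)-5-[(2R)-2-(tert-butyldimethylsilyloxy)-3-oxopropyl]-1,3-dioxolan-4-one (dialdehyde; tert-butyl cis to the silyloxy arm)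
Conditions: O3, CH2Cl2, −78 °C; then PPh3, −78 °C → rt; rapid filtration through silica, used at once
Reagents that add atoms: ozone, [O-][O+]=O
Why: Ozonolysis (1,3-dipolar cycloaddition, cycloreversion, ozonide formation) followed by reduction with PPh3 cleaves the terminal and the styryl alkene to the C3 and C4 aldehydes without acid or base, so the α-silyloxy centre C5 keeps its configuration and the β-oxygenated aldehyde does not eliminate.

Step 7
Reactants: 11 dialdehyde
Product: 12 5-O-(tert-butyldimethylsilyl)quinic acid as its (S)-configured pivalaldehyde acetal across O1 and the carboxyl group (spiro-dioxolanone, tert-butyl cis to C6; O3 and O4 free and cis, O5 trans to O4)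
Conditions: SmI2 (0.1 M in THF, 3 equiv), t-BuOH (3 equiv), THF, −78 °C → rt, slow addition of 11, high dilution
Reagents that add atoms: none
Why: Single-electron transfer from divalent samarium to an aldehyde gives a samarium ketyl, whose C3 carbon adds to the C4 carbonyl carbon (or the two ketyls couple within one samarium-bridged complex), and a second electron transfer with protonation by t-BuOH releases the diol. The closest known reaction type is the SmI2 pinacol cyclization of 1,6-dialdehydes that carry an α-alkoxy or α-silyloxy group, which gives cis-cyclohexane-1,2-diols anti to that group. The cyclohexane (C1–C6) closes in a 6-exo-trig mode through the new C3–C4 bond. C3 and C4 are set cis to each other because both oxygens stay bound to trivalent samarium while the C–C bond forms, and C4 is set trans to C5 because the bulky silyloxy group and the samarium-bound O4 avoid each other sterically and electrostatically; O1, on the face of the incoming diol, may serve as a further donor to the metal. The step needs chemoselectivity for the two aldehydes over the acetal-lactone and for ring closure over intermolecular coupling or reductive loss of the α-silyloxy group: aldehydes are reduced far faster than a hindered ester at −78 °C without HMPA, high dilution favours cyclization, and a silyl ether is a poor leaving group from a ketyl.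

Step 8
Reactants: 12 3,4-diol
Product: 13 3,5-bis-O-(tert-butyldimethylsilyl)quinic acid pivalaldehyde acetal (O4 free)
Conditions: TBSCl (1.1 equiv), imidazole, DMF, 0 °C → rt
Reagents that add atoms: tert-butyldimethylsilyl chloride, CC(C)(C)[Si](C)(C)Cl
Why: Sterically controlled monosilylation: O3 has a methylene neighbour whereas O4 lies between C3 and the silyloxy-bearing C5, the same order of reactivity that leaves O4 free when quinate esters are silylated at O3 and O5.

Step 9
Reactants: 13 3,5-bis-silyl ether; 14 4-tert-butoxy-4-oxobutanoic acid (mono-tert-butyl succinate)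
Product: 15 4-O-(4-tert-butoxy-4-oxobutanoyl)-3,5-bis-O-(tert-butyldimethylsilyl)quinic acid pivalaldehyde acetal
Conditions: DCC (1.5 equiv), DMAP (1 equiv), CH2Cl2, rt
Reagents that add atoms: none
Why: Steglich esterification (O-acylisourea then N-acylpyridinium) acylates the only free hydroxyl, the hindered O4, for which a full equivalent of DMAP is used, with retention at C4 because the C–O bond is not broken.

Step 10
Reactants: 15 succinylated bis-silyl ether
Product: 16 4-O-(4-tert-butoxy-4-oxobutanoyl)quinic acid pivalaldehyde acetal (O3 and O5 free)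
Conditions: HF·pyridine, pyridine, THF, 0 °C → rt
Reagents that add atoms: none
Why: Fluoride cleaves both secondary Si–O bonds (formation of the strong Si–F bond) in a medium buffered on the acidic side, in which the tert-butyl ester and the acetal-lactone are stable and no alkoxide is formed that could move the O4 acyl group to O3 or O5.

Step 11
Reactants: 17 caffeic acid
Product: 19 (E)-3-[3,4-bis(methoxymethoxy)phenyl]prop-2-enoic acid, via methoxymethyl ester 18 (not isolated)
Conditions: MOMCl (3.5 equiv), i-Pr2NEt, CH2Cl2, 0 °C → rt; then LiOH, THF/H2O, rt; cold aqueous HCl to pH 4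
Reagents that add atoms: chloromethyl methyl ether, COCCl; lithium hydroxide, [Li+].[OH-] (its oxygen ends in the carboxyl OH)
Why: Williamson-type alkylation of both phenols and of the carboxylate by MOMCl followed by saponification of the very labile methoxymethyl ester gives the free acid carrying acid-labile phenol protection, the E alkene being inert to both operations.

Step 12
Reactants: 16 3,5-diol; 19 protected caffeic acid
Product: 20 3,5-bis-O-[(E)-3,4-bis(methoxymethoxy)cinnamoyl]-4-O-(4-tert-butoxy-4-oxobutanoyl)quinic acid pivalaldehyde acetal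
Conditions: 19 (3 equiv), DCC (3 equiv), DMAP (0.3 equiv), CH2Cl2, 0 °C → rt
Reagents that add atoms: none
Why: Double Steglich esterification acylates the two secondary hydroxyls O3 and O5 with excess activated cinnamic acid, the only other hydroxyl (O1) being locked in the acetal, and proceeds with retention at C3 and C5 since only O–H bonds are broken.

Step 13
Reactants: 20 fully protected triester
Product: 21 3,5-di-O-[(E)-caffeoyl]-4-O-succinylquinic acid (target)
Conditions: TFA/H2O (9:1), 0 °C → rt
Reagents that add atoms: none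
Why: Brønsted-acid global deprotection: aqueous TFA hydrolyses the four methoxymethyl aryl ethers and the pivalaldehyde acetal through oxocarbenium ions and cleaves the tert-butyl ester through the tert-butyl cation, whereas the three secondary carboxylic esters, the cinnamoyl alkenes and all stereocentres are stable to acid at room temperature.

Compound list
1 | (S)-malic acid | OC(=O)C[C@H](O)C(=O)O | starting material
2 | pivalaldehyde | CC(C)(C)C=O | starting material
3 | [(2S,4S)-2-tert-butyl-5-oxo-1,3-dioxolan-4-yl]acetic acid | OC(=O)C[C@H](O2)C(=O)O[C@H]2C(C)(C)C | intermediate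
4 | allyl bromide | C=CCBr | starting material
5 | [(2S,4S)-2-tert-butyl-5-oxo-4-(prop-2-en-1-yl)-1,3-dioxolan-4-yl]acetic acid | OC(=O)C[C@](O2)(C(=O)O[C@H]2C(C)(C)C)CC=C | intermediate
6 | (E)-tributyl(2-phenylethenyl)stannane | CCCC[Sn](CCCC)(CCCC)/C=C/c1ccccc1 | starting material
7 | [(2S,4S)-2-tert-butyl-5-oxo-4-(prop-2-en-1-yl)-1,3-dioxolan-4-yl]acetyl chloride | ClC(=O)C[C@](O2)(C(=O)O[C@H]2C(C)(C)C)CC=C | intermediate
8 | (2S,5S)-2-tert-butyl-5-[(3E)-2-oxo-4-phenylbut-3-en-1-yl]-5-(prop-2-en-1-yl)-1,3-dioxolan-4-one | O=C(/C=C/c1ccccc1)C[C@](O2)(C(=O)O[C@H]2C(C)(C)C)CC=C | intermediate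
9 | (2S,5S)-2-tert-butyl-5-[(2R,3E)-2-hydroxy-4-phenylbut-3-en-1-yl]-5-(prop-2-en-1-yl)-1,3-dioxolan-4-one | O[C@@H](/C=C/c1ccccc1)C[C@](O2)(C(=O)O[C@H]2C(C)(C)C)CC=C | intermediate
10 | (2S,5S)-2-tert-butyl-5-[(2R,3E)-2-(tert-butyldimethylsilyloxy)-4-phenylbut-3-en-1-yl]-5-(prop-2-en-1-yl)-1,3-dioxolan-4-one | CC(C)(C)[Si](C)(C)O[C@@H](/C=C/c1ccccc1)C[C@](O2)(C(=O)O[C@H]2C(C)(C)C)CC=C | intermediate
11 | (2S,5R)-2-tert-butyl-5-(2-oxoethyl)-5-[(2R)-2-(tert-butyldimethylsilyloxy)-3-oxopropyl]-1,3-dioxolan-4-one | O=C[C@H](O[Si](C)(C)C(C)(C)C)C[C@](O2)(C(=O)O[C@H]2C(C)(C)C)CC=O | intermediate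
12 | 5-O-(tert-butyldimethylsilyl)quinic acid pivalaldehyde acetal across O1 and the carboxyl group (3,4-diol free) | O[C@H]1[C@H](O[Si](C)(C)C(C)(C)C)C[C@](O2)(C(=O)O[C@H]2C(C)(C)C)C[C@H]1O | intermediate
13 | 3,5-bis-O-(tert-butyldimethylsilyl)quinic acid pivalaldehyde acetal (O4 free) | O[C@H]1[C@H](O[Si](C)(C)C(C)(C)C)C[C@](O2)(C(=O)O[C@H]2C(C)(C)C)C[C@H]1O[Si](C)(C)C(C)(C)C | intermediate
14 | 4-tert-butoxy-4-oxobutanoic acid | OC(=O)CCC(=O)OC(C)(C)C | starting material
15 | 4-O-(4-tert-butoxy-4-oxobutanoyl)-3,5-bis-O-(tert-butyldimethylsilyl)quinic acid pivalaldehyde acetal | CC(C)(C)OC(=O)CCC(=O)O[C@H]1[C@H](O[Si](C)(C)C(C)(C)C)C[C@](O2)(C(=O)O[C@H]2C(C)(C)C)C[C@H]1O[Si](C)(C)C(C)(C)C | intermediate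
16 | 4-O-(4-tert-butoxy-4-oxobutanoyl)quinic acid pivalaldehyde acetal (O3 and O5 free) | CC(C)(C)OC(=O)CCC(=O)O[C@H]1[C@H](O)C[C@](O2)(C(=O)O[C@H]2C(C)(C)C)C[C@H]1O | intermediate
17 | caffeic acid | OC(=O)/C=C/c1ccc(O)c(O)c1 | starting material
18 | methoxymethyl (E)-3-[3,4-bis(methoxymethoxy)phenyl]prop-2-enoate | COCOC(=O)/C=C/c1ccc(OCOC)c(OCOC)c1 | intermediate
19 | (E)-3-[3,4-bis(methoxymethoxy)phenyl]prop-2-enoic acid | OC(=O)/C=C/c1ccc(OCOC)c(OCOC)c1 | intermediate
20 | 3,5-bis-O-[(E)-3,4-bis(methoxymethoxy)cinnamoyl]-4-O-(4-tert-butoxy-4-oxobutanoyl)quinic acid pivalaldehyde acetal | CC(C)(C)OC(=O)CCC(=O)O[C@H]1[C@H](OC(=O)/C=C/c2ccc(OCOC)c(OCOC)c2)C[C@](O3)(C(=O)O[C@H]3C(C)(C)C)C[C@H]1OC(=O)/C=C/c1ccc(OCOC)c(OCOC)c1 | intermediate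
21 | 3,5-di-O-[(E)-caffeoyl]-4-O-succinylquinic acid | O=C(O)CCC(=O)O[C@H]1[C@H](OC(=O)/C=C/c2ccc(O)c(O)c2)C[C@](O)(C(=O)O)C[C@H]1OC(=O)/C=C/c1ccc(O)c(O)c1 | target

Total step count: 13. Longest linear sequence: 12 steps (steps 1–10, 12 and 13 from (S)-malic acid; step 11 is a one-step side branch).

Steps most likely to fail

Step 7. The cyclization may show poor facial control relative to C5, or the dialdehyde may be lost to intermolecular coupling or aldol-type self-condensation before it cyclizes. The fallback sets out from silyl ether 10 and avoids both the dialdehyde and the reductive coupling. Ring-closing metathesis with the second-generation Grubbs catalyst RuCl2(=CHPh)(PCy3)(H2IMes) in CH2Cl2 at 40 °C should expel styrene and give the C3=C4 cyclohexene, 5-O-(tert-butyldimethylsilyl)-3,4-didehydro-3,4-dideoxyquinic acid pivalaldehyde acetal F1. Dihydroxylation of F1 with catalytic OsO4 and N-methylmorpholine N-oxide in acetone/water should then deliver both oxygens to the face opposite the allylic C5 silyloxy group and so return to the route at diol 12.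

Step 4. The oxazaborolidine may discriminate poorly between the styryl group and the β-branched CH2 substituent, or conjugate reduction may compete. The fallback sets out from acid 5 and sets C5 on an alkynyl ketone instead. Acid chloride 7, made as in step 3, would be coupled with phenylacetylene (PdCl2(PPh3)2, CuI, Et3N, THF, rt; acyl Sonogashira coupling) to the ynone (2S,5S)-2-tert-butyl-5-(2-oxo-4-phenylbut-3-yn-1-yl)-5-(prop-2-en-1-yl)-1,3-dioxolan-4-one F2. Asymmetric transfer hydrogenation with RuCl[(R,R)-TsDPEN](p-cymene) in 2-propanol, whose sense is governed by the alkynyl group and little by the alkyl side, should give the (R)-propargylic alcohol F3. Semi-hydrogenation (H2, Pd/CaCO3 poisoned with Pb(OAc)2, quinoline, EtOAc) would give the (Z)-allylic alcohol F4, and TBSCl with imidazole the (Z)-configured silyl ether F5. Ozonolysis of F5 under the conditions of step 6 comes back to the route at dialdehyde 11.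

Step 12. DMAP may promote migration of the O4 succinyl group to the neighbouring free O3 or O5 before they are acylated, and acylation of the more hindered O3 may stay incomplete. The fallback sets out from diol 16 and builds the cinnamoyl units on the ring without a basic acyl-transfer step. Heating 16 with Meldrum's acid in toluene (no base) should give the 3,5-bis-O-(carboxyacetyl) diester, the bis(malonate half-ester) F6. Knoevenagel–Doebner condensation of F6 with 3,4-dihydroxybenzaldehyde (pyridine, piperidine cat., rt → 40 °C) should form both (E)-caffeoyl esters with free catechols, 3,5-di-O-caffeoyl-4-O-(4-tert-butoxy-4-oxobutanoyl)quinic acid pivalaldehyde acetal F7. Treatment of F7 with TFA/H2O as in step 13 removes the tert-butyl ester and the acetal and arrives at target 21.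

Further compounds
F1 | step 7 | 5-O-(tert-butyldimethylsilyl)-3,4-didehydro-3,4-dideoxyquinic acid pivalaldehyde acetal (C3=C4 cyclohexene) | C1=C[C@H](O[Si](C)(C)C(C)(C)C)C[C@](O2)(C(=O)O[C@H]2C(C)(C)C)C1
F2 | step 4 | (2S,5S)-2-tert-butyl-5-(2-oxo-4-phenylbut-3-yn-1-yl)-5-(prop-2-en-1-yl)-1,3-dioxolan-4-one | O=C(C#Cc1ccccc1)C[C@](O2)(C(=O)O[C@H]2C(C)(C)C)CC=C
F3 | step 4 | (2S,5S)-2-tert-butyl-5-[(2R)-2-hydroxy-4-phenylbut-3-yn-1-yl]-5-(prop-2-en-1-yl)-1,3-dioxolan-4-one | O[C@@H](C#Cc1ccccc1)C[C@](O2)(C(=O)O[C@H]2C(C)(C)C)CC=C
F4 | step 4 | (2S,5S)-2-tert-butyl-5-[(2R,3Z)-2-hydroxy-4-phenylbut-3-en-1-yl]-5-(prop-2-en-1-yl)-1,3-dioxolan-4-one | O[C@@H](/C=C\c1ccccc1)C[C@](O2)(C(=O)O[C@H]2C(C)(C)C)CC=C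
F5 | step 4 | (2S,5S)-2-tert-butyl-5-[(2R,3Z)-2-(tert-butyldimethylsilyloxy)-4-phenylbut-3-en-1-yl]-5-(prop-2-en-1-yl)-1,3-dioxolan-4-one | CC(C)(C)[Si](C)(C)O[C@@H](/C=C\c1ccccc1)C[C@](O2)(C(=O)O[C@H]2C(C)(C)C)CC=C
F6 | step 12 | 3,5-bis-O-(carboxyacetyl)-4-O-(4-tert-butoxy-4-oxobutanoyl)quinic acid pivalaldehyde acetal | CC(C)(C)OC(=O)CCC(=O)O[C@H]1[C@H](OC(=O)CC(=O)O)C[C@](O2)(C(=O)O[C@H]2C(C)(C)C)C[C@H]1OC(=O)CC(=O)O
F7 | step 12 | 3,5-di-O-[(E)-caffeoyl]-4-O-(4-tert-butoxy-4-oxobutanoyl)quinic acid pivalaldehyde acetal | CC(C)(C)OC(=O)CCC(=O)O[C@H]1[C@H](OC(=O)/C=C/c2ccc(O)c(O)c2)C[C@](O3)(C(=O)O[C@H]3C(C)(C)C)C[C@H]1OC(=O)/C=C/c1ccc(O)c(O)c1
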